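# Total synthesis proposal for CNP0361406.12: one Diels–Alder template, run in both mirror-image series, for the core and the side chain

## Analysis of the target

The target is a diester of two terpenoid halves, numbered here as follows: a cyclohexane C1 (isopropyl, methine C14) – C2 – C3 – C4 (OH and C13H2O) – C5 – C6, cis-fused through C5–C6 to the seven-membered lactone C7(=O)–O8–C9H2–C10(C12O2H)=C11H; and the acyl group C9'(=O)–C8'(C10'H2OH)=C7'H–C1' on O13, whose C1' belongs to the cyclohexene C1'–C2'=C3'(C11'H2OH)–C4'–C5'–C6'(isopropyl). The core has four stereocentres (1R,4S,5S,6R in this numbering), with C14 on C1, C13 on C4, C7 on C5 and C11 on C6 on one face of the ring and the tertiary hydroxyl on the other, and the side chain has two (1'R,6'S), cis to each other. When the side-chain ring is laid on the core ring (C6' on C1, C1' on C6, C3' on C4) both centres have the opposite sense, so the side chain is the decarboxylated, dehydrated relative of the core in the mirror-image series. Sensitive points are the lactone (an allylic ester of an acrylate), two enoates with γ-hydrogens on stereocentres (C6, and the doubly allylic C1'), and a tertiary alcohol β to the lactone carbonyl (retro-aldol, elimination). The most serious hazard is a free C13 hydroxyl: it is γ to the C7 acyl group and would take that acyl group over to form a five-membered lactone, so O13 must be acylated as soon as it is set free. The difficulty is therefore the all-cis array with a quaternary carbinol on a flexible ring, made in one absolute series for the core and in the other for the side chain. The feature the plan rests on is that C14 (on C1) and C13 (on C4) are 1,4-cis and can be tied as the two carbons of an etheno bridge, which turns the cyclohexane into a bicyclo[2.2.2]octene with C1 and C4 as bridgeheads and C7 and C11 as endo substituents. The side-chain ring contains the same 1,4 pair (isopropyl carbon on C6', C11' on C3') once an oxygen on C3' and a carboxyl on C2' are added back.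

## Retrosynthetic reasoning

42 from 41 from 39. Only O–Si bonds and one ester O–C(CH3)3 bond are cut. Acid 41 is freed first and the three silyl ethers are removed last under acidic fluoride, because the final compound carries a β-hydroxy lactone and an acyloxy alcohol that should not see base.

39 from 38 from 37. The isopropyl group of 39 is traced back to the isopropenyl group of 38 and then to the C1 acetyl group (C14=O) of 37. This is done after the two halves are joined, so that O13 never has to be protected and released again beside the C7 lactone. The forward steps must methylenate an epimerisable methyl ketone without enolising it and must hydrogenate a 1,1-disubstituted alkene in the presence of three trisubstituted ones.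

37 from 35 and 34. The ester bond O13–C9' is the natural seam between the halves. The forward acylation has to be faster than attack of the C13 hydroxyl on C7, so alcohol 35 is made under non-basic conditions and acylated at once with acid 34.

35 from 18 from 17. C13 (as formyl) and C14 (as acetyl) in 18 are joined to a C=C bond; this is the ozonolysis retron. C1 and C4 become bridgeheads of a bicyclo[2.2.2]octene, and "all on one face" becomes "endo, syn to the etheno bridge". The lactone is already closed in 17, so C7 is tied up when C13 is reduced.

17 from 15 from 14 from 9 and 12; 9 from 8; 12 from 10. The oxepinone is opened at O8–C7 (lactonisation of 15) and at C10=C11 (Horner–Wadsworth–Emmons olefination giving 14). C11 as an aldehyde and C7 as a carboxyl are then the two carbons of the cis-fused lactol 9, which is the hydrolysed form of lactone acetal 8. Phosphonate 12 brings C9, C10 and C12 and is made by alkoxymethylation of 10.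

8 from 3 and 7 (key disconnection). The bonds C4–C5 and C1–C6 are cut. The six-membered ring opens to the 1-silyloxy-3-methylcyclohexa-1,3-diene 3 and the butenolide 7, whose acetal carbon is the only stereocentre. One cycloaddition then has to set C1, C4, C5 and C6.

3 from 1 (through 2); 7 from 5 and 6; 5 from 4. Diene 3 is the linear silyl dienol ether of enone 1. Dienophile 7 is the acetal of hydroxyfuranone 5, the photo-oxidation product of 4, with auxiliary alcohol 6, obtained as one epimer by crystallisation.

34 from 32 from 31. The C2'=C3' alkene of 32 is the retron of a dehydrative decarboxylation. Putting a carboxyl back on C2' and a hydroxyl on C3' gives the β-hydroxy acid 31 with exactly the substitution pattern of the core ring, in the opposite absolute series.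

31 from 29 from 28 from 27 from 25 from 24 from 22 from 21 from 3 and 20; 20 from 5 and 19. The same cycloaddition, olefination and ozonolysis are run with the antipodal auxiliary 19. Here the five-membered lactone between C11' and the C2' carboxyl, the hazard of the core series, is formed on purpose in 27. It protects both groups while the acetyl group is turned into isopropyl (28, 29). It is then opened with transfer of the silyl group from the tertiary to the primary oxygen, which exposes the β-hydroxy acid 31.

## Alternatives that were turned down

Alternative 1: Disconnection of the side-chain cyclohexene at C1'–C6' and C4'–C5'. The forward step is an enantioselective Diels–Alder reaction of the terminal diene of trienoate A2 with imide A3 on a chiral bis(oxazoline) complex of Cu(OTf)2, giving cis cyclohexene imide A1 with the (E)-acrylate arm already attached.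
- For: it is catalytic; the cis relation follows from the (E)-diene and the endo rule; the 1- and 3-substituents of the diene both direct the acyl carbon to C6'; and the doubly allylic C1' never passes through an aldehyde.
- Against: the diene of A2 is conjugated to an ester and therefore electron-poor, so its reaction with an electron-poor dienophile should be slow, and the triene offers a second diene unit and a dienophilic enoate. The imide must still be turned into isopropyl (methyl ketone, methylenation, selective hydrogenation) with C6' epimerisable. Most important, the step sets two of six stereocentres on the easier ring and leaves the all-cis core with its quaternary carbinol untouched.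
- Comparison: for the side chain alone A1 should be reached in fewer steps than acid 34 here (about eight against eleven), so on step economy for that half the alternative is stronger. The chosen plan offers instead one cycloaddition that sets all four core centres and, with the other auxiliary antipode, both side-chain centres, so one reaction and one set of follow-up operations serve both halves.

Alternative 2: Disconnection of C10=C11. The forward step is ring-closing metathesis of diene A5 (vinyl on C6, 2-(acyloxymethyl)acrylate on the C5 carboxyl) with loss of ethene, giving oxepinone A4.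
- For: neutral conditions, no E/Z question because the ring dictates the geometry, and one step where the chosen route uses three (olefination, desilylation, lactonisation). On this ring closure the alternative is as strong or stronger.
- Against: it creates no stereocentre. A5 already needs C1, C4, C5 and C6, which in practice would come from a cis-fused lactol of the kind of 9. Metathesis of a monosubstituted alkene with a 1,1-disubstituted acrylate to a trisubstituted enoate in a seven-membered ring is a slow closure that needs a second-generation Hoveyda–Grubbs catalyst and heat. A4 also carries a silyl-protected O13 whose later release beside the C7 lactone invites the acyl shift described above.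
- Comparison: it is an end-game rather than an answer to the stereochemical problem. It is kept here as the fallback for step 7.

Alternative 3: Disconnection of C5–C7 and C4–O. The forward step oxidises carbazate A7, on the C6 hydroxymethyl arm of a cyclohexene, to an alkoxycarbonyl radical that adds 5-exo to C5; the tertiary C4 radical is capped by tert-butylperoxyl to give γ-lactone peroxide A6.
- For: two bonds, one ring and two stereocentres, including the quaternary C4–O, in one step; 5-exo closure makes the cis ring fusion at C5 reliable; the C4 oxygen is put in late on a simple cyclohexene, which is more direct than carrying it from the first step as here.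
- Against: the configuration at C4 depends on the face at which a planar tertiary radical meets a peroxyl radical, with substrate control only; the acyl radical can lose CO2; and radical–radical capture needs a high stationary peroxyl concentration. The lactone formed is the wrong one: it ties C7 to the C6 arm at the alcohol oxidation level, so it must be opened, the arm oxidised to an epimerisable aldehyde beside a free carboxyl, olefinated and re-lactonised, and the peroxide reduced. A7 must itself be made as a single cis enantiomer first.
- Comparison: the chosen cycloaddition sets the four centres under auxiliary control and delivers C7 and C11 at the right oxidation levels as a lactone acetal.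

Key step: step 4

Remark on the chemistry: 5 and 12 are racemic, and the lactols 9 and 22 are anomeric mixtures drawn without configuration at the lactol carbon. Neither matters, because these centres are set by crystallisation (steps 3 and 11) or become sp2 (steps 7 and 14).

## Route

### Shared building blocks and the core series (steps 1–10)

Step 1
Reactants: 1 3-methylcyclohex-2-en-1-one
Product: 3 tert-butyl(dimethyl)[(3-methylcyclohexa-1,3-dien-1-yl)oxy]silane, via bromomagnesium dienolate 2 (not isolated)
Conditions: MeMgBr (1.1 equiv), FeCl3 (3 mol %), Et2O, −20 °C; TBSOTf, DMPU, −20 → 0 °C; distillation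
Reagents that add atoms: tert-butyldimethylsilyl trifluoromethanesulfonate, CC(C)(C)[Si](C)(C)OS(=O)(=O)C(F)(F)F
Why: Iron-catalysed Grignard deprotonation removes the ring γ-proton of the enone and gives the linear, fully conjugated dienolate, which is silylated on oxygen (thermodynamic silyl dienol ether formation). The cross-conjugated kinetic isomer is avoided, and any exocyclic isomer is a fixed transoid diene that cannot enter step 4.

Step 2
Reactants: 4 furfural
Product: 5 5-hydroxyfuran-2(5H)-one
Conditions: O2, hν (visible), rose bengal (cat.), MeOH, 20 °C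
Reagents that add atoms: dioxygen, O=O
Why: Dye-sensitised singlet-oxygen [4+2] addition to the furan, then methanolysis of the endoperoxide with loss of the formyl carbon as its methyl ester (photo-oxygenation of furfural).

Step 3
Reactants: 5 5-hydroxyfuran-2(5H)-one; 6 (+)-menthol
Product: 7 (5S)-5-[(1S,2R,5S)-menthyloxy]furan-2(5H)-one
Conditions: CSA (cat.), benzene, reflux, Dean–Stark; crystallisation from petroleum ether, mother liquor re-equilibrated with CSA
Reagents that add atoms: none
Why: Acid-catalysed acetalisation of the hemiacylal with the secondary alcohol. The two C5 epimers interconvert under acid and the (5S) epimer crystallises, so the acetal stereocentre is set by crystallisation-induced epimerisation.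

Step 4
Reactants: 3 silyl dienol ether; 7 (5S)-menthyloxyfuranone
Product: 8 endo bicyclo[2.2.2]octene lactone acetal with bridgehead silyloxy group
Conditions: toluene (2 M), BHT (cat.), 100 °C, sealed tube; diene used in twofold excess and the surplus recovered by distillation
Reagents that add atoms: none
Why: A concerted but asynchronous normal-demand Diels–Alder reaction in which the HOMO of diene 3, raised by the 1-silyloxy and 3-methyl donors, meets the LUMO of butenolide 7. Both donors put the largest HOMO coefficient on the unsubstituted diene terminus (future C1), which bonds to the β-carbon of the lactone (future C6), so the silyloxy terminus (future C4) ends up next to the carbonyl-bearing carbon (future C5), the usual orientation of 1-oxygenated dienes. The cyclohexane C1–C6 closes in this single suprafacial [4+2] event as one ring of the bicyclo[2.2.2]octene, the CH2–CH2 unit of the diene becoming C2–C3 and C(CH3)=CH the etheno bridge (future C14 and C13). C5 and C6 are cis because the ring alkene of 7 adds suprafacially, and they lie syn to the etheno bridge because the lactone carbonyl overlaps with the diene in the endo transition state (Alder rule). C1 and C4 are bridgeheads, so their relative configuration is fixed by the ring, and their absolute sense, like that of C5 and C6, follows from the face of 7 that is attacked: the diene approaches anti to the menthyloxy group on the acetal carbon. The step thus needs regio-, endo- and facial selectivity; the donor pattern of 3 secures the first, the cis-locked carbonyl of the five-membered dienophile the second, and the (5S) acetal centre the third. The closest known reactions are endo additions of 1-silyloxycyclohexa-1,3-dienes to cyclic enones and anhydrides and anti-selective additions of cyclic dienes to 5-menthyloxyfuranones.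

Step 5
Reactants: 8 endo lactone acetal
Product: 9 lactol (pseudo-acid) of the core series
Conditions: TFA/H2O (4:1), CH2Cl2, 0 °C → rt
Reagents that add atoms: water, O
Why: Acid-catalysed hydrolysis of the acyloxy acetal. The product stays closed as the lactol, so no free aldehyde is present and C5 and C6 remain cis; the bridgehead silyl ether is tertiary, hindered and cannot ionise.

Step 6
Reactants: 10 tert-butyl (diethoxyphosphoryl)acetate
Product: 12 tert-butyl 2-(diethoxyphosphoryl)-3-[(triisopropylsilyl)oxy]propanoate, via sodium salt 11 (not isolated)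
Conditions: NaH (1.0 equiv), THF, 0 °C; (iPr3SiO)CH2Cl (0.9 equiv), 0 °C → rt
Reagents that add atoms: (triisopropylsiloxy)methyl chloride, ClCO[Si](C(C)C)(C(C)C)C(C)C
Why: C-alkylation of the stabilised phosphonoacetate carbanion with an α-chloro ether (alkoxymethylation), a very reactive electrophile; a slight excess of carbanion suppresses double alkylation.

Step 7
Reactants: 9 lactol; 12 silyloxymethyl phosphonate
Product: 14 core bicyclic acid with (E)-enoate arm, via sodium aldehyde carboxylate 13 (not isolated)
Conditions: 12 (2.5 equiv), NaH (2.4 equiv), THF, 0 °C; then 9, 0 °C → rt; aq. NaH2PO4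
Reagents that add atoms: none
Why: Horner–Wadsworth–Emmons olefination of a lactol: the sodium salt of 12, made in the flask with NaH, first opens 9 to the aldehyde carboxylate 13, a further equivalent adds to the aldehyde, and the oxaphosphetane collapses to the trisubstituted enoate (C10=C11). With an α-branched aldehyde and a tert-butyl ester the isomer with C6 trans to the ester, (E), should prevail; the cis C5/C6 relation is that of the lactol, and the low temperature limits enolisation of the aldehyde.

Step 8
Reactants: 14 core bicyclic acid with silyl-protected arm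
Product: 15 core hydroxy acid
Conditions: HF·pyridine, pyridine, THF, 0 °C → rt
Reagents that add atoms: none
Why: Buffered HF·pyridine removes the primary triisopropylsilyl ether (fluoride desilylation); the hindered tertiary bridgehead silyl ether and the tert-butyl ester stay.

Step 9
Reactants: 15 core hydroxy acid
Product: 17 tricyclic oxepinone lactone tert-butyl ester, via mixed anhydride 16 (not isolated)
Conditions: 2,4,6-Cl3C6H2COCl, Et3N, THF, rt; slow addition to DMAP, toluene, 80 °C (2 mM)
Reagents that add atoms: none
Why: Yamaguchi lactonisation: the mixed anhydride of the C5 carboxyl is attacked under DMAP catalysis and high dilution by the cis-disposed primary allylic alcohol (O8–C7 bond). Only the (E)-enoate, with C6 cis to the hydroxymethyl group, can close the seven-membered ring, so any (Z)-isomer from step 7 is left behind.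

Step 10
Reactants: 17 tricyclic oxepinone lactone
Product: 18 core keto aldehyde
Conditions: O3, pyridine (3 equiv), CH2Cl2, −78 °C (Sudan Red 7B end point)
Reagents that add atoms: ozone, [O-][O+]=O
Why: Ozonolysis: ozone attacks the electron-rich trisubstituted bridge alkene much faster than the ester-conjugated C10=C11; pyridine intercepts the carbonyl oxide, so ketone and aldehyde form directly without an ozonide or over-oxidation. C1 and C4, until now bridgeheads, become ring stereocentres carrying acetyl and formyl on the same face; 18 is the storage point of the core series.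

### Side-chain series (steps 11–21)

Step 11
Reactants: 5 5-hydroxyfuran-2(5H)-one; 19 (−)-menthol
Product: 20 (5R)-5-[(1R,2S,5R)-menthyloxy]furan-2(5H)-one
Conditions: CSA (cat.), benzene, reflux, Dean–Stark; crystallisation from petroleum ether, mother liquor re-equilibrated with CSA
Reagents that add atoms: none
Why: The mirror image of step 3: acetalisation and crystallisation-induced epimerisation give the (5R) epimer with the antipodal auxiliary.

Step 12
Reactants: 3 silyl dienol ether; 20 (5R)-menthyloxyfuranone
Product: 21 enantiomer of adduct 8
Conditions: toluene (2 M), BHT (cat.), 100 °C, sealed tube; diene used in twofold excess and the surplus recovered by distillation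
Reagents that add atoms: none
Why: The same endo, anti-selective Diels–Alder reaction as step 4 with the enantiomeric dienophile, so regio- and endo-control are identical and the absolute sense of all four new centres is inverted.

Step 13
Reactants: 21 enantiomeric lactone acetal
Product: 22 lactol of the side-chain series
Conditions: TFA/H2O (4:1), CH2Cl2, 0 °C → rt
Reagents that add atoms: water, O
Why: Acid hydrolysis of the acyloxy acetal as in step 5; the closed lactol keeps the two endo substituents cis.

Step 14
Reactants: 22 lactol; 12 silyloxymethyl phosphonate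
Product: 24 side-chain bicyclic acid with (E)-enoate arm, via sodium aldehyde carboxylate 23 (not isolated)
Conditions: 12 (2.5 equiv), NaH (2.4 equiv), THF, 0 °C; then 22, 0 °C → rt; aq. NaH2PO4; chromatographic removal of any (Z)-isomer
Reagents that add atoms: none
Why: Horner–Wadsworth–Emmons olefination as in step 7, through the ring-opened aldehyde carboxylate 23. It builds C7'=C8' with C1' trans to the ester, (E), and brings in C9' and the protected C10' hydroxymethyl group.

Step 15
Reactants: 24 side-chain bicyclic acid
Product: 25 side-chain keto aldehyde acid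
Conditions: O3, pyridine (3 equiv), CH2Cl2, −78 °C (Sudan Red 7B end point)
Reagents that add atoms: ozone, [O-][O+]=O
Why: Chemoselective ozonolysis of the electron-rich bridge alkene as in step 10. C6' receives acetyl and C3' formyl, cis to each other and to the arm and the carboxyl.

Step 16
Reactants: 25 side-chain keto aldehyde acid
Product: 27 side-chain γ-lactone ketone, via hydroxy acid 26 (not isolated)
Conditions: NaBH(OAc)3, AcOH, CH2Cl2, 0 °C → rt; PPTS (cat.), CH2Cl2, rt
Reagents that add atoms: none
Why: The acyloxyborohydride reduces the aldehyde but not the ketone or the esters (chemoselective hydride reduction). The resulting γ-hydroxy acid closes to the cis-fused γ-lactone, which protects both O11' and the C2' carboxyl during the next two steps.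

Step 17
Reactants: 27 side-chain γ-lactone ketone
Product: 28 side-chain isopropenyl lactone
Conditions: Zn, CH2Br2, TiCl4, THF (Lombardo reagent, aged at 5 °C); CH2Cl2, 0 °C → rt
Reagents that add atoms: dibromomethane (as the zinc/titanium methylene reagent), BrCBr
Why: Lombardo methylenation: the non-basic methylene reagent converts ketones but not esters or lactones and does not enolise, so the epimerisable C6' next to the acetyl group is kept.

Step 18
Reactants: 28 side-chain isopropenyl lactone
Product: 29 side-chain isopropyl lactone
Conditions: H2 (1 atm), RhCl(PPh3)3 (10 mol %), benzene/EtOH (1:1), rt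
Reagents that add atoms: none
Why: Homogeneous hydrogenation with RhCl(PPh3)3 reduces the unhindered 1,1-disubstituted alkene much faster than the trisubstituted conjugated enoate; no stereocentre is formed.

Step 19
Reactants: 29 side-chain isopropyl lactone
Product: 31 side-chain β-hydroxy acid with primary silyl ether, via ring-opened lithium carboxylate 30 (not isolated)
Conditions: LiOH (3 equiv), THF/H2O (3:1), rt → 40 °C; AcOH to pH 5, 0 °C
Reagents that add atoms: lithium hydroxide, [Li+].[OH-]
Why: Saponification opens the γ-lactone (the tert-butyl enoate is inert to hydroxide). The freed C11' alkoxide then takes the silyl group from the neighbouring tertiary oxygen through a five-membered silicate (base-mediated 1,4 O→O silyl migration, driven by relief of strain at the tertiary ether). Acidification therefore gives a β-hydroxy acid that can no longer relactonise.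

Step 20
Reactants: 31 side-chain β-hydroxy acid
Product: 32 side-chain cyclohexene tert-butyl ester
Conditions: Me2NCH(OCH2CMe3)2, toluene, 100 °C
Reagents that add atoms: none
Why: Dehydrative decarboxylation of a β-hydroxy acid with a formamide acetal: the tertiary hydroxyl is activated as the formamidinium ether and leaves with loss of CO2 from the neighbouring carboxylate, so the alkene can only form between C2' and C3'. C1' and C6' are untouched and stay cis.

Step 21
Reactants: 32 side-chain cyclohexene tert-butyl ester
Product: 34 side-chain acid, via trimethylsilyl ester 33 (not isolated)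
Conditions: TMSOTf, 2,6-lutidine, CH2Cl2, 0 °C; aq. NaH2PO4
Reagents that add atoms: none
Why: Silyl triflate with 2,6-lutidine converts the tert-butyl ester into the silyl ester with loss of isobutene (alkyl–oxygen cleavage) and leaves the two primary silyl ethers alone; aqueous work-up frees the acid.

### Coupling and end-game (steps 22–27)

Step 22
Reactants: 18 core keto aldehyde
Product: 35 core primary alcohol
Conditions: NaBH(OAc)3, AcOH, CH2Cl2, 0 °C; cold pH 7 work-up; used at once
Reagents that add atoms: none
Why: Chemoselective acyloxyborohydride reduction of the aldehyde, leaving the methyl ketone, enoate and lactone. No alkoxide is generated, which keeps the C13 hydroxyl from attacking C7 or taking over the neighbouring silyl group before it is acylated.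

Step 23
Reactants: 35 core primary alcohol; 34 side-chain acid
Product: 37 coupled keto ester, via mixed anhydride 36 (not isolated)
Conditions: 34 (1.3 equiv), 2,4,6-Cl3C6H2COCl, Et3N, toluene, rt; then 35, DMAP, toluene, 0 °C → rt
Reagents that add atoms: none
Why: Yamaguchi esterification: the pre-formed mixed anhydride of 34 acylates the primary C13 alcohol under DMAP catalysis. Intermolecular acylation by an activated anhydride is expected to outrun intramolecular attack on the unactivated lactone carbonyl C7.

Step 24
Reactants: 37 coupled keto ester
Product: 38 coupled isopropenyl compound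
Conditions: Zn, CH2Br2, TiCl4, THF (Lombardo reagent, aged at 5 °C); CH2Cl2, 0 °C → rt
Reagents that add atoms: dibromomethane (as the zinc/titanium methylene reagent), BrCBr
Why: Lombardo methylenation as in step 17: ketone-selective in the presence of three esters and a lactone and non-basic, so C1 is not epimerised.

Step 25
Reactants: 38 coupled isopropenyl compound
Product: 39 fully protected target
Conditions: H2 (1 atm), RhCl(PPh3)3 (10 mol %), benzene/EtOH (1:1), rt
Reagents that add atoms: none
Why: Homogeneous hydrogenation: RhCl(PPh3)3 reduces the 1,1-disubstituted isopropenyl group selectively over the three trisubstituted alkenes (C10=C11, C7'=C8', C2'=C3'), as in step 18.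

Step 26
Reactants: 39 fully protected target
Product: 41 tris-silylated acid, via trimethylsilyl ester 40 (not isolated)
Conditions: TMSOTf, 2,6-lutidine, CH2Cl2, 0 °C; aq. NaH2PO4
Reagents that add atoms: none
Why: Selective conversion of the only tert-butyl ester (C12) into the silyl ester with loss of isobutene, as in step 21. Silyl ethers, the O13 ester and the lactone are untouched, and work-up frees the C12 acid.

Step 27
Reactants: 41 tris-silylated acid
Product: 42 CNP0361406.12
Conditions: 48% aq. HF, MeCN, 0 °C → rt
Reagents that add atoms: none
Why: Acidic fluoride desilylation cleaves the two primary silyl ethers and, more slowly, the hindered tertiary one. No base is present, so neither acyl migration from O13 nor retro-aldol opening at C4–C5 is provoked.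

## Compound list

1 | 3-methylcyclohex-2-en-1-one | CC1=CC(=O)CCC1 | starting material
2 | bromomagnesium 3-methylcyclohexa-1,3-dien-1-olate (linear dienolate) | CC1=CCCC(O[Mg]Br)=C1 | intermediate
3 | tert-butyl(dimethyl)[(3-methylcyclohexa-1,3-dien-1-yl)oxy]silane | CC1=CCCC(O[Si](C)(C)C(C)(C)C)=C1 | intermediate
4 | furfural (furan-2-carbaldehyde) | O=Cc1ccco1 | starting material
5 | 5-hydroxyfuran-2(5H)-one (racemic) | O=C1OC(O)C=C1 | intermediate
6 | (+)-menthol, (1S,2R,5S)-5-methyl-2-(propan-2-yl)cyclohexan-1-ol | CC(C)[C@H]1CC[C@H](C)C[C@@H]1O | starting material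
7 | (5S)-5-[(1S,2R,5S)-menthyloxy]furan-2(5H)-one | O=C1O[C@H](O[C@H]2C[C@@H](C)CC[C@@H]2C(C)C)C=C1 | intermediate
8 | endo adduct: 7-[(tert-butyldimethylsilyl)oxy]-3-[(1S,2R,5S)-menthyloxy]-5-methyl-3a,4,7,7a-tetrahydro-4,7-ethano-2-benzofuran-1(3H)-one; lactone ring syn to the C5=C6 bridge, menthyloxy trans to C4 across the lactone ring, silyloxy on the bridgehead next to the carbonyl-bearing carbon | CC1=C[C@]2(O[Si](C)(C)C(C)(C)C)CC[C@H]1[C@H]3[C@@H]2C(=O)O[C@@H]3O[C@H]4C[C@@H](C)CC[C@@H]4C(C)C | intermediate
9 | lactol of 8: same skeleton and configuration with OH in place of menthyloxy (both anomers) | CC1=C[C@]2(O[Si](C)(C)C(C)(C)C)CC[C@H]1[C@H]3[C@@H]2C(=O)OC3O | intermediate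
10 | tert-butyl (diethoxyphosphoryl)acetate | CCOP(=O)(OCC)CC(=O)OC(C)(C)C | starting material
11 | sodium salt (carbanion) of 10 | CCOP(=O)(OCC)[CH-]C(=O)OC(C)(C)C.[Na+] | intermediate
12 | tert-butyl 2-(diethoxyphosphoryl)-3-[(triisopropylsilyl)oxy]propanoate (racemic) | CCOP(=O)(OCC)C(CO[Si](C(C)C)(C(C)C)C(C)C)C(=O)OC(C)(C)C | intermediate
13 | sodium 1-[(tert-butyldimethylsilyl)oxy]-3-formyl-5-methylbicyclo[2.2.2]oct-5-ene-2-carboxylate (ring-opened 9; formyl and carboxylate cis and syn to C5=C6, core series) | CC1=C[C@]2(O[Si](C)(C)C(C)(C)C)CC[C@H]1[C@H](C=O)[C@@H]2C(=O)[O-].[Na+] | intermediate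
14 | 1-[(tert-butyldimethylsilyl)oxy]-5-methyl-3-[(1E)-3-tert-butoxy-3-oxo-2-{[(triisopropylsilyl)oxy]methyl}prop-1-en-1-yl]bicyclo[2.2.2]oct-5-ene-2-carboxylic acid; carboxyl and alkenyl arm cis and both syn to C5=C6 (core series) | CC1=C[C@]2(O[Si](C)(C)C(C)(C)C)CC[C@H]1[C@H](/C=C(\CO[Si](C(C)C)(C(C)C)C(C)C)C(=O)OC(C)(C)C)[C@@H]2C(=O)O | intermediate
15 | hydroxy acid: 14 with free hydroxymethyl on the arm | CC1=C[C@]2(O[Si](C)(C)C(C)(C)C)CC[C@H]1[C@H](/C=C(\CO)C(=O)OC(C)(C)C)[C@@H]2C(=O)O | intermediate
16 | mixed anhydride of the ring carboxyl of 15 with 2,4,6-trichlorobenzoic acid | CC1=C[C@]2(O[Si](C)(C)C(C)(C)C)CC[C@H]1[C@H](/C=C(\CO)C(=O)OC(C)(C)C)[C@@H]2C(=O)OC(=O)c3c(Cl)cc(Cl)cc3Cl | intermediate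
17 | tricyclic lactone: seven-membered lactone C7(=O)–O8–C9–C10=C11 cis-fused to the bicyclo[2.2.2]octene on the side of its C=C bridge; tert-butyl ester on C10, silyloxy on the bridgehead next to C5 | CC1=C[C@]2(O[Si](C)(C)C(C)(C)C)CC[C@H]1[C@@H]3C=C(C(=O)OC(C)(C)C)COC(=O)[C@@H]32 | intermediate
18 | core keto aldehyde: cyclohexane with C1 acetyl, C4 formyl and C4 silyloxy, cis-fused oxepinone with C12 tert-butyl ester; acetyl, formyl, C7 and C11 on one face, silyloxy on the other | CC(=O)[C@H]1CC[C@@](O[Si](C)(C)C(C)(C)C)(C=O)[C@H]2C(=O)OCC(C(=O)OC(C)(C)C)=C[C@@H]12 | intermediate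
19 | (−)-menthol, (1R,2S,5R)-5-methyl-2-(propan-2-yl)cyclohexan-1-ol | CC(C)[C@@H]1CC[C@@H](C)C[C@H]1O | starting material
20 | (5R)-5-[(1R,2S,5R)-menthyloxy]furan-2(5H)-one | O=C1O[C@@H](O[C@@H]2C[C@H](C)CC[C@H]2C(C)C)C=C1 | intermediate
21 | enantiomer of 8 | CC1=C[C@@]2(O[Si](C)(C)C(C)(C)C)CC[C@@H]1[C@@H]3[C@H]2C(=O)O[C@H]3O[C@@H]4C[C@H](C)CC[C@H]4C(C)C | intermediate
22 | enantiomer of 9 (both anomers) | CC1=C[C@@]2(O[Si](C)(C)C(C)(C)C)CC[C@@H]1[C@@H]3[C@H]2C(=O)OC3O | intermediate
23 | enantiomer of 13 (ring-opened 22, side-chain series) | CC1=C[C@@]2(O[Si](C)(C)C(C)(C)C)CC[C@@H]1[C@@H](C=O)[C@H]2C(=O)[O-].[Na+] | intermediate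
24 | enantiomer of 14 | CC1=C[C@@]2(O[Si](C)(C)C(C)(C)C)CC[C@@H]1[C@@H](/C=C(\CO[Si](C(C)C)(C(C)C)C(C)C)C(=O)OC(C)(C)C)[C@H]2C(=O)O | intermediate
25 | side-chain keto aldehyde acid: cyclohexane C1'–C6' with the (E)-arm on C1', carboxyl on C2', formyl (C11') and silyloxy on C3', acetyl on C6'; arm, carboxyl, formyl and acetyl cis, silyloxy trans (drawn open; may close to the hydroxy lactone) | CC(=O)[C@@H]1CC[C@](O[Si](C)(C)C(C)(C)C)(C=O)[C@H](C(=O)O)[C@@H]1/C=C(\CO[Si](C(C)C)(C(C)C)C(C)C)C(=O)OC(C)(C)C | intermediate
26 | hydroxy acid: 25 with C11' as CH2OH | CC(=O)[C@@H]1CC[C@](O[Si](C)(C)C(C)(C)C)(CO)[C@H](C(=O)O)[C@@H]1/C=C(\CO[Si](C(C)C)(C(C)C)C(C)C)C(=O)OC(C)(C)C | intermediate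
27 | side-chain γ-lactone ketone: C2' carboxyl closed on O11' (cis-fused five-membered lactone across C2'–C3'), C3' silyloxy, C6' acetyl, arm on C1' | CC(=O)[C@@H]1CC[C@]2(O[Si](C)(C)C(C)(C)C)COC(=O)[C@@H]2[C@@H]1/C=C(\CO[Si](C(C)C)(C(C)C)C(C)C)C(=O)OC(C)(C)C | intermediate
28 | 27 with isopropenyl in place of acetyl on C6' | C=C(C)[C@@H]1CC[C@]2(O[Si](C)(C)C(C)(C)C)COC(=O)[C@@H]2[C@@H]1/C=C(\CO[Si](C(C)C)(C(C)C)C(C)C)C(=O)OC(C)(C)C | intermediate
29 | 27 with isopropyl in place of acetyl on C6' | CC(C)[C@@H]1CC[C@]2(O[Si](C)(C)C(C)(C)C)COC(=O)[C@@H]2[C@@H]1/C=C(\CO[Si](C(C)C)(C(C)C)C(C)C)C(=O)OC(C)(C)C | intermediate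
30 | lithium carboxylate from opening of 29: C3' silyloxy, C11' free OH | CC(C)[C@@H]1CC[C@](O[Si](C)(C)C(C)(C)C)(CO)[C@H](C(=O)[O-])[C@@H]1/C=C(\CO[Si](C(C)C)(C(C)C)C(C)C)C(=O)OC(C)(C)C.[Li+] | intermediate
31 | side-chain β-hydroxy acid: C3' free tertiary OH, C11' tert-butyldimethylsilyl ether, C2' carboxyl, C6' isopropyl, arm on C1' | CC(C)[C@@H]1CC[C@](O)(CO[Si](C)(C)C(C)(C)C)[C@H](C(=O)O)[C@@H]1/C=C(\CO[Si](C(C)C)(C(C)C)C(C)C)C(=O)OC(C)(C)C | intermediate
32 | tert-butyl (2E)-3-[(1R,6S)-3-{[(tert-butyldimethylsilyl)oxy]methyl}-6-(propan-2-yl)cyclohex-2-en-1-yl]-2-{[(triisopropylsilyl)oxy]methyl}prop-2-enoate | CC(C)[C@@H]1CCC(CO[Si](C)(C)C(C)(C)C)=C[C@@H]1/C=C(\CO[Si](C(C)C)(C(C)C)C(C)C)C(=O)OC(C)(C)C | intermediate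
33 | trimethylsilyl ester of 34 | CC(C)[C@@H]1CCC(CO[Si](C)(C)C(C)(C)C)=C[C@@H]1/C=C(\CO[Si](C(C)C)(C(C)C)C(C)C)C(=O)O[Si](C)(C)C | intermediate
34 | (2E)-3-[(1R,6S)-3-{[(tert-butyldimethylsilyl)oxy]methyl}-6-(propan-2-yl)cyclohex-2-en-1-yl]-2-{[(triisopropylsilyl)oxy]methyl}prop-2-enoic acid | CC(C)[C@@H]1CCC(CO[Si](C)(C)C(C)(C)C)=C[C@@H]1/C=C(\CO[Si](C(C)C)(C(C)C)C(C)C)C(=O)O | intermediate
35 | core primary alcohol: 18 with C13 as CH2OH | CC(=O)[C@H]1CC[C@@](O[Si](C)(C)C(C)(C)C)(CO)[C@H]2C(=O)OCC(C(=O)OC(C)(C)C)=C[C@@H]12 | intermediate
36 | mixed anhydride of 34 with 2,4,6-trichlorobenzoic acid | CC(C)[C@@H]1CCC(CO[Si](C)(C)C(C)(C)C)=C[C@@H]1/C=C(\CO[Si](C(C)C)(C(C)C)C(C)C)C(=O)OC(=O)c2c(Cl)cc(Cl)cc2Cl | intermediate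
37 | coupled keto ester: 35 acylated on O13 by 34 (C1 acetyl, C4 silyloxy, C12 tert-butyl ester) | CC(=O)[C@H]1CC[C@@](O[Si](C)(C)C(C)(C)C)(COC(=O)/C(=C/[C@H]3C=C(CO[Si](C)(C)C(C)(C)C)CC[C@H]3C(C)C)CO[Si](C(C)C)(C(C)C)C(C)C)[C@H]2C(=O)OCC(C(=O)OC(C)(C)C)=C[C@@H]12 | intermediate
38 | 37 with isopropenyl in place of acetyl on C1 | C=C(C)[C@H]1CC[C@@](O[Si](C)(C)C(C)(C)C)(COC(=O)/C(=C/[C@H]3C=C(CO[Si](C)(C)C(C)(C)C)CC[C@H]3C(C)C)CO[Si](C(C)C)(C(C)C)C(C)C)[C@H]2C(=O)OCC(C(=O)OC(C)(C)C)=C[C@@H]12 | intermediate
39 | fully protected target: C4 and C11' tert-butyldimethylsilyl ethers, C10' triisopropylsilyl ether, C12 tert-butyl ester | CC(C)[C@H]1CC[C@@](O[Si](C)(C)C(C)(C)C)(COC(=O)/C(=C/[C@H]3C=C(CO[Si](C)(C)C(C)(C)C)CC[C@H]3C(C)C)CO[Si](C(C)C)(C(C)C)C(C)C)[C@H]2C(=O)OCC(C(=O)OC(C)(C)C)=C[C@@H]12 | intermediate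
40 | C12 trimethylsilyl ester of 41 | CC(C)[C@H]1CC[C@@](O[Si](C)(C)C(C)(C)C)(COC(=O)/C(=C/[C@H]3C=C(CO[Si](C)(C)C(C)(C)C)CC[C@H]3C(C)C)CO[Si](C(C)C)(C(C)C)C(C)C)[C@H]2C(=O)OCC(C(=O)O[Si](C)(C)C)=C[C@@H]12 | intermediate
41 | tris-silylated acid: 39 with free C12 carboxylic acid | CC(C)[C@H]1CC[C@@](O[Si](C)(C)C(C)(C)C)(COC(=O)/C(=C/[C@H]3C=C(CO[Si](C)(C)C(C)(C)C)CC[C@H]3C(C)C)CO[Si](C(C)C)(C(C)C)C(C)C)[C@H]2C(=O)OCC(C(=O)O)=C[C@@H]12 | intermediate
42 | CNP0361406.12: core lactone acid (1R,4S,5S,6R in the numbering above) esterified on O13 with (2E)-2-(hydroxymethyl)-3-[(1R,6S)-3-(hydroxymethyl)-6-(propan-2-yl)cyclohex-2-en-1-yl]prop-2-enoic acid | CC(C)[C@H]1CC[C@@](O)(COC(=O)/C(=C/[C@H]2C=C(CO)CC[C@H]2C(C)C)CO)[C@H]2C(=O)OCC(C(=O)O)=C[C@@H]12 | target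

## Step count and least certain steps

Total step count: 27 steps.

Longest linear sequence: 17 steps, through the side-chain branch (4 → 5 → 20 → 21 → 22 → 24 → 25 → 27 → 28 → 29 → 31 → 32 → 34 → 37 → 38 → 39 → 41 → 42). The core branch from 4 to 42 is 14 steps.

Step 4 (key step; step 12 is its mirror image). The cycloaddition may be slow at the hindered silyloxy-bearing diene terminus, the diene may isomerise by 1,5-hydrogen shift at the temperature needed, or endo and regio control may erode through a stepwise Mukaiyama–Michael pathway with silyl transfer. Fallback: the same two bonds are made with a symmetrical, far more reactive dienophile and the absolute configuration is introduced afterwards by resolution. Diene 3 and maleic anhydride (toluene, 0 °C → rt) should give the racemic endo anhydride F1 with no regiochemical question. LiAlH(OtBu)3 (THF, −78 °C) reduces the less hindered carbonyl, the one remote from the silyloxy bridgehead, to the lactol, that is, the racemate of 9 and 22. Acetalisation with 6 (CSA, benzene, reflux) then gives 8 and the diastereomeric menthyl acetal F2, separable by chromatography or crystallisation. The fallback sets out from 3 and comes back to the route at 8; F2 is hydrolysed under the conditions of step 13 to 22, so both antipodes are used.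

Step 23. The free C13 hydroxyl of 35 may attack the lactone carbonyl C7 (translactonisation to the five-membered lactone with release of the C9 alcohol) or take over the neighbouring silyl group under the amine bases, faster than the hindered neopentyl-type alcohol is acylated. Fallback: the roles of nucleophile and electrophile are reversed. Alcohol 35 is mesylated at once (MsCl, Et3N, CH2Cl2, −20 °C) to the neopentyl mesylate F3, which is inert to the conditions of steps 24 and 25 and gives the C1-isopropenyl mesylate F4 and the C1-isopropyl mesylate F5. Fluoride (TBAF, THF, 0 °C → rt) removes the tertiary silyl group and the alkoxide closes the spiro-epoxide F6. The caesium salt of 34 (Cs2CO3, DMF, 60 °C) opens the epoxide at its CH2 terminus, C13, to give the C4-hydroxy ester F7. TMSOTf/2,6-lutidine then gives the hydroxy acid F8 (any trimethylsilyl ether formed on O4 is lost in the work-up or in the last operation), and aqueous HF in MeCN gives 42. The fallback sets out from 35 and comes back at 42.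

Step 19. The silyl shift from the tertiary to the primary oxygen may be slow or incomplete in aqueous base, so that acidification returns lactone 29, or the primary silyl ether may be lost. Fallback: the shift is carried out earlier on an anhydrous alkoxide and the lactone is never formed. The sodium salt of 25 is reduced with NaBH4 in EtOH/CH2Cl2 at −78 °C (aldehyde only) and warmed with K2CO3, so that the C11' alkoxide takes the silyl group, giving the keto β-hydroxy acid F9. Lombardo methylenation (Zn, CH2Br2, TiCl4) with excess reagent gives the isopropenyl β-hydroxy acid F10, and hydrogenation with RhCl(PPh3)3 gives 31. The fallback sets out from 25 and comes back at 31.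

Step 5 (and step 13). In aqueous acid strong enough for the acyloxy acetal, the bridgehead silyl ether may be lost or the trisubstituted bridge alkene protonated. Fallback: the acetal is opened at the acyl carbon under base instead. LiOH (1.0 equiv, THF/H2O, 0 °C) saponifies 8; the hemiacetal collapses to 6 and the lithium aldehyde carboxylate F11. Because the hydroxide is consumed, the solution ends near neutral, and acidification to pH 4 closes F11 to 9. The fallback sets out from 8 and comes back at 9.

Step 7 (and step 14). Loss of the cis relation by enolisation of the liberated aldehyde, or poor E/Z selectivity in forming the trisubstituted enoate, may occur. Fallback for the core: the ring alkene is made by metathesis, where the ring fixes the geometry. Lactol 9 is methylenated (Ph3P=CH2 from Ph3PCH3Br and KN(SiMe3)2, THF, 0 °C) to the vinyl acid F12. Its caesium carboxylate is alkylated with tert-butyl 2-(bromomethyl)acrylate (Cs2CO3, DMF) to the diene ester F13. Ring-closing metathesis with the second-generation Hoveyda–Grubbs catalyst (toluene, 80 °C) gives 17. The fallback sets out from 9 and comes back at 17.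

## Further compounds

F1 | step 4 | racemic endo 1-[(tert-butyldimethylsilyl)oxy]-5-methylbicyclo[2.2.2]oct-5-ene-2,3-dicarboxylic anhydride (one enantiomer drawn) | CC1=C[C@]2(O[Si](C)(C)C(C)(C)C)CC[C@H]1[C@H]3[C@@H]2C(=O)OC3=O
F2 | step 4 | (1S,2R,5S)-menthyl acetal of the antipodal bicycle (diastereomer of 8, menthyloxy anti) | CC1=C[C@@]2(O[Si](C)(C)C(C)(C)C)CC[C@@H]1[C@@H]3[C@H]2C(=O)O[C@H]3O[C@H]4C[C@@H](C)CC[C@@H]4C(C)C
F3 | step 23 | O13 methanesulfonate of 35 | CC(=O)[C@H]1CC[C@@](O[Si](C)(C)C(C)(C)C)(COS(C)(=O)=O)[C@H]2C(=O)OCC(C(=O)OC(C)(C)C)=C[C@@H]12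
F4 | step 23 | F3 with isopropenyl in place of acetyl on C1 | C=C(C)[C@H]1CC[C@@](O[Si](C)(C)C(C)(C)C)(COS(C)(=O)=O)[C@H]2C(=O)OCC(C(=O)OC(C)(C)C)=C[C@@H]12
F5 | step 23 | F3 with isopropyl in place of acetyl on C1 | CC(C)[C@H]1CC[C@@](O[Si](C)(C)C(C)(C)C)(COS(C)(=O)=O)[C@H]2C(=O)OCC(C(=O)OC(C)(C)C)=C[C@@H]12
F6 | step 23 | spiro-epoxide (C4–O–C13) of the core lactone, C12 tert-butyl ester | CC(C)[C@H]1CC[C@@]3(CO3)[C@H]2C(=O)OCC(C(=O)OC(C)(C)C)=C[C@@H]12
F7 | step 23 | 39 without the C4 silyl group (free tertiary alcohol) | CC(C)[C@H]1CC[C@@](O)(COC(=O)/C(=C/[C@H]3C=C(CO[Si](C)(C)C(C)(C)C)CC[C@H]3C(C)C)CO[Si](C(C)C)(C(C)C)C(C)C)[C@H]2C(=O)OCC(C(=O)OC(C)(C)C)=C[C@@H]12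
F8 | step 23 | 41 without the C4 silyl group (free tertiary alcohol, free C12 acid) | CC(C)[C@H]1CC[C@@](O)(COC(=O)/C(=C/[C@H]3C=C(CO[Si](C)(C)C(C)(C)C)CC[C@H]3C(C)C)CO[Si](C(C)C)(C(C)C)C(C)C)[C@H]2C(=O)OCC(C(=O)O)=C[C@@H]12
F9 | step 19 | keto β-hydroxy acid: 31 with acetyl in place of isopropyl on C6' | CC(=O)[C@@H]1CC[C@](O)(CO[Si](C)(C)C(C)(C)C)[C@H](C(=O)O)[C@@H]1/C=C(\CO[Si](C(C)C)(C(C)C)C(C)C)C(=O)OC(C)(C)C
F10 | step 19 | isopropenyl β-hydroxy acid: 31 with isopropenyl in place of isopropyl on C6' | C=C(C)[C@@H]1CC[C@](O)(CO[Si](C)(C)C(C)(C)C)[C@H](C(=O)O)[C@@H]1/C=C(\CO[Si](C(C)C)(C(C)C)C(C)C)C(=O)OC(C)(C)C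
F11 | step 5 | lithium 1-[(tert-butyldimethylsilyl)oxy]-3-formyl-5-methylbicyclo[2.2.2]oct-5-ene-2-carboxylate (cis, endo) | CC1=C[C@]2(O[Si](C)(C)C(C)(C)C)CC[C@H]1[C@H](C=O)[C@@H]2C(=O)[O-].[Li+]
F12 | step 7 | 1-[(tert-butyldimethylsilyl)oxy]-3-ethenyl-5-methylbicyclo[2.2.2]oct-5-ene-2-carboxylic acid (cis, endo) | CC1=C[C@]2(O[Si](C)(C)C(C)(C)C)CC[C@H]1[C@H](C=C)[C@@H]2C(=O)O
F13 | step 7 | 2-(tert-butoxycarbonyl)prop-2-en-1-yl ester of F12 | CC1=C[C@]2(O[Si](C)(C)C(C)(C)C)CC[C@H]1[C@H](C=C)[C@@H]2C(=O)OCC(=C)C(=O)OC(C)(C)C
A1 | alternative 1 | cis cyclohexene imide carrying the (E)-acrylate arm | COC(=O)/C(CO[Si](C)(C)C(C)(C)C)=C/[C@H]1C=C(CO[Si](C)(C)C(C)(C)C)CC[C@H]1C(=O)N2CCOC2=O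
A2 | alternative 1 | methyl (2E,4E)-2,6-bis{[(tert-butyldimethylsilyl)oxy]methyl}hepta-2,4,6-trienoate | COC(=O)/C(CO[Si](C)(C)C(C)(C)C)=C/C=C/C(=C)CO[Si](C)(C)C(C)(C)C
A3 | alternative 1 | 3-(prop-2-enoyl)-1,3-oxazolidin-2-one | C=CC(=O)N1CCOC1=O
A4 | alternative 2 | protected bicyclic core with the oxepinone closed (C13 silyl ether, C12 2-(trimethylsilyl)ethyl ester) | CC(C)[C@H]1CC[C@@](O)(CO[Si](C)(C)C(C)(C)C)[C@H]2C(=O)OCC(C(=O)OCC[Si](C)(C)C)=C[C@@H]12
A5 | alternative 2 | metathesis precursor: C6 vinyl, C5 carboxyl esterified with 2-(trimethylsilyl)ethyl 2-(hydroxymethyl)acrylate | CC(C)[C@H]1CC[C@@](O)(CO[Si](C)(C)C(C)(C)C)[C@@H](C(=O)OCC(=C)C(=O)OCC[Si](C)(C)C)[C@H]1C=C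
A6 | alternative 3 | cis-fused γ-lactone with tertiary tert-butyl peroxide at C4 | CC(C)[C@H]1CC[C@@](OOC(C)(C)C)(CO[Si](C)(C)C(C)(C)C)[C@H]2C(=O)OC[C@@H]12
A7 | alternative 3 | carbazate of the cis cyclohexenylmethanol (C4=C5 alkene, C13 silyl ether) | CC(C)[C@H]1CCC(CO[Si](C)(C)C(C)(C)C)=C[C@H]1COC(=O)NN
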